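The runs come from a simulation on assumed constants; noise was put on by code.

**One number.** I decide to fold this flask into one number before looking at anything else.

| flask | starting material | partner | second reagent | third reagent | remark | time |
|---|---|---|---|---|---|---|
| dawn | 0.42 M | 0.80 equiv | 1.3 equiv | 0.95 equiv | run made earlier |  |
| winter | 0.66 M | 0.80 equiv | 1.3 equiv | 0.95 equiv | run made earlier |  |
| summer | 0.30 M | 1.6 equiv | 1.3 equiv | 0.95 equiv | run made earlier |  |
| flask | 0.30 M | 0.800 equiv | 1.30 equiv | 0.950 equiv |  | 12 h |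

| run | time / h | intermediate B / % | intermediate A / % | target / % | starting material / % | side product / % |
|---|---|---|---|---|---|---|
| dawn | 2.00 | 11.3 | 5.5 | 1.8 | 81.5 | 4.1 |
| dawn | 4.00 | 15.7 | 3.2 | 3.2 | 68.2 | 5.6 |
| dawn | 6.00 | 17.1 | 3.4 | 2.8 | 60.2 | 15.2 |
| dawn | 8.00 | 15.1 | 2.3 | 4.9 | 54.4 | 24.1 |
| dawn | 10.0 | 11.5 | 1.7 | 6.2 | 46.1 | 28.5 |
| dawn | 12.0 | 7.5 | 0 | 6.6 | 44.5 | 33.4 |
| winter | 0.833 | 9.3 | 4.5 | 0.6 | 85.8 | 0 |
| winter | 2.50 | 16.7 | 4.4 | 1.7 | 69.0 | 5.3 |
| winter | 4.00 | 20.5 | 2.9 | 4.5 | 60.4 | 12.6 |
| winter | 6.00 | 16.4 | 1.7 | 7.8 | 49.0 | 19.4 |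
| winter | 10.0 | 12.4 | 0.9 | 13.0 | 38.2 | 34.2 |
| winter | 12.0 | 7.1 | 2.1 | 13.3 | 34.2 | 37.1 |
| summer | 1.00 | 5.0 | 7.6 | 0 | 85.7 | 0 |
| summer | 3.00 | 19.2 | 8.2 | 1.9 | 62.7 | 6.1 |
| summer | 6.00 | 22.9 | 5.9 | 4.2 | 46.5 | 21.5 |
| summer | 8.00 | 20.2 | 5.9 | 3.6 | 38.4 | 31.4 |
| summer | 12.0 | 12.7 | 4.1 | 8.4 | 28.2 | 46.7 |

(each reading ± 1 percentage point)

- the analysis behind the earlier runs scatters by 1 percentage point, standard deviation
- a reading or a percentage of target counts all its forms, free or not
- a reading or a percentage of starting material is of its free form alone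

1. the species that holds most of what was charged as starting material, at 12 h (intermediate A / side product / intermediate B / target / starting material)
2. the largest share itself, whichever of these holds it, in percent of the starting material charged

The runs do not read partner, so I assume that it reacts with starting material one for one, with constant k. Then N = k·c·t, with c the charged partner concentration, counts the pseudo-first-order lifetimes that starting material has had against the charged partner. For M equivalents of partner, with E = exp((1−M)N/M), the free fraction is f = (1−M)E/(E−M).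

Dawn at 8.00 h and winter at 6.00 h give a mean k of 0.365 /M/h. For the flask, N is 1.05 and f is 51.9%. That is over half, so starting material holds most.

**Is one enough?** At equal equivalents, yes: dawn at 4.00 h has N of 0.491 and reads 68.2%, while winter at 2.50 h has 0.482 and reads 69.0%. Across equivalents, no: for summer I reckon 23.8% and it reads 28.2%. The flask has dawn's equivalents.

**The result.** The forecast says starting material at 53%, range 47% to 59%, “about 53% of the starting material remains free at 12 h”, slightly above my figure.

The flask gives starting material at 52.7%. Partner then stands at 42.2% of its own charge. N implies a starting half-life of t·ln(2)/N = 7.91 h, and dividing by that remainder gives 18.7 h; the flask's half-life by this step at 12.0 h is 20 h.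

    starting material + partner → intermediate A (k = 9.41 × 10⁻⁵ /M/s)
    second reagent + intermediate A → intermediate B (k = 9.66 × 10⁻⁴ /M/s)
    third reagent + intermediate B → target (k = 3.81 × 10⁻⁵ /M/s)
    starting material + target ⇌ idle adduct, settled at all times (K = 1.90 /M)
    intermediate B → side product (k = 6.50 × 10⁻⁵ /s)

**Longer reading.** The same flask read at 50 h has N of 4.38, so f is 27.3%. It computes to 27.2%, and side product holds most, at 60.4%.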